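Late in Saturday's run the readings of c(L) stay level, and late in Friday's they fall.

| flask | Z | E | J | D | remark | time |
|---|---|---|---|---|---|---|
| Saturday's | 26 mM | 2 equiv | 1.1 equiv | 0.05 mol% | run made earlier |  |
| Friday's | 26 mM | 2 equiv | 6.2 equiv | 0.05 mol% | run made earlier |  |
| south | 26 mM | 2.00 equiv | 1.00 equiv | 0.05 mol% |  | 30 min |
| north-east | 26 mM | 2.00 equiv | 2.00 equiv | 0.05 mol% |  | 30 min |
| west | 26 mM | 2.00 equiv | 4.00 equiv | 0.05 mol% |  | 30 min |

| Saturday's: time / min | Saturday's: L / % | Friday's: time / min | Friday's: L / % |
|---|---|---|---|
| 2.50 | 21.1 | 1.50 | 9.1 |
| 8.00 | 31.3 | 4.00 | 8.8 |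
| 15.0 | 29.9 | 10.0 | 6.1 |
| 20.0 | 30.6 | 20.0 | 4.5 |

(standard deviation of a reading: 1 percentage point)

- in percentages every species weighs as the Z in it: one X counts as two

- which of the two there is more of at the end, counted by the Z in each, south (L / X)
- which of the two there is more of at the end, counted by the Z in each, north-east (L / X)
- which of the two there is more of at the end, counted by the Z in each, west (L / X)
- final L, as a percentage of the Z charged, in south
- final L, as a percentage of the Z charged, in north-east
- final L, as a percentage of the Z charged, in west

What do the late readings say? Saturday's last three L readings average 30.6%, flat within the scatter, while Friday's go from 9.1% down to 4.5%.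

What separates the two runs? J: 1.1 equiv on Saturday, 6.2 equiv on Friday, at the same E. The run with more J reads less L.

How could J cost L? J is a second substrate, so I suppose that each J takes one E and each Z takes one E on its way to L. Then the balance of E, in equivalents of Z, says that E charged equals what J took, plus what Z took, plus what is left.

What do you carry from that? South has 1.00 equiv of spare E, the E charged minus the J charged. By the balance, what Z took is the spare plus the J left minus the E left. Saturday's spare is 0.900 equiv, Friday's −4.20 equiv, north-east's 0 equiv, west's −2.00 equiv. In west, E is the limiting reagent against J.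

But Friday's spare is negative and L still appears. Right: on my supposition J and Z share E, and the L readings don't give the split. So the spare ranks flasks and gives no yield.

Then commit. South's spare lies 0.100 equiv above Saturday's, so I put south's L near Saturday's 30.6%, and north-east's and west's lower.

The forecast says the runs suggest that “J drives L on to X”. It gives L of 36% in south, 13% in north-east and 5.5% in west, with marks X, X, X. We part on south, where its figure stands above mine.

    Z + E + D → D + L (k = 3710 M⁻² s⁻¹)
    J + E + D → D + Q (k = 11100 M⁻² s⁻¹)
    Z + L → X (k = 0.0418 M⁻¹ s⁻¹)
    2 D ⇌ G (K = 2.40 × 10⁷ M⁻¹, k = 79.4 M⁻¹ s⁻¹)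

South ends at 28.6% of L against 47.2% of X, north-east at 14.9% against 42.1%, west at 4.69% against 26.9%. In south 7.68% of the J charged remains, beside 27.7% of the E. South's spare 1.00 equiv plus the J left minus the E left then says that Z took 0.522 equiv of E. A neighbouring flask, west's recipe but with 1.60 equiv of J, has a spare of 0.400 equiv, by which Z took 0.421 equiv of E, and it ends at 19.7% of L.

All runs are calculated on assumed constants; the scatter is artificial.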